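0.0757 h⁻¹ of the J charged: that was the rate of making X that I read from the north run. I read it at 5.00 h from the X standing plus half the Q, taking each Q as one X joined to one J; at 2.50 h the same sum gave 0.0778 h⁻¹.

| setting | north | flask |
|---|---|---|
| J | 0.20 M | 0.20 M |
| E | 0.48 M | 0.240 M |
| remark | run made earlier |  |
| time |  | 6.0 d |

north run (percent of the J charged)

| time / h | X / % | Q / % |
|---|---|---|
| 2.50 | 8.0 | 22.9 |
| 4.00 | 10.5 | 40.6 |
| 5.00 | 12.0 | 51.7 |
| 8.00 | 23.6 | 68.2 |
| 12.0 | 28.4 | 68.9 |
| 20.0 | 27.0 | 68.7 |
| 30.0 | 28.2 | 68.5 |

(scatter of a reading: 0.5 percentage points)

- in percentages every species weighs as the J in it: one Q counts as two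
- at the start none of J is in solution
- a reading or a percentage of X counts all its forms, free or not

1. the X standing at 6.0 d, as a percentage of the J charged
2. the Q standing at 6.0 d, as a percentage of the J charged

Between 4.00 h and 5.00 h in the north run, the rise of Q read as X being eaten at 0.0555 h⁻¹, so making still led. Dividing by the mean X and the mean J left gave a capture constant of 1.16 h⁻¹.

That comparison drifts, as I took eating to go with X times J left and both change. I therefore defined the crossing share, the level at which X equals J left while making equals eating: the square root of making over capture, 25.6% in the north run.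

I assumed making follows E, so half the E gives this flask 18.1%. Keeping the north ratio of last X reading to crossing share, I estimated 19.9% X for this flask and, from the north sum of X and Q at that reading, 76.8% Q.

Could E fail? The north readings put the X made at 0.125 M from 0.48 M of E, and this flask charges 0.240 M of E against 0.20 M of J, so I took J as the limiting reagent. Is the time enough? By my reckoning X minus J left climbs at twice the making rate, which puts the end of J in this flask near 15.8 h, shorter than 6.0 d.

The forecast differed: 62.5% X and 34.4% Q, reasoning that “E is exhausted at the kink”.

The flask gave 18.0% X and 74.1% Q.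

    J ⇌ L, rate k1*(cs1 - [L]) while solid is left; crystals form when [L] > cs1 (solubility = 5.10 mM, k = 39.0 h⁻¹)
    L + E → X (k = 7.40 L mol⁻¹ h⁻¹)
    2 L → D (k = 20.0 L mol⁻¹ h⁻¹)
    G ⇌ X, rate k4*(cs4 - [X]) while solid is left; crystals form when [X] > cs4 (solubility = 49.0 mM, k = 10.0 h⁻¹)
    J + X → Q (k = 5.90 L mol⁻¹ h⁻¹)

In the flask at 0.281 d dissolved X was made 1.14 times faster than it was used up, going into its other forms counted as use, and the X at the asked time lay close to the crossing share of 18.1%. My 19.9% ran 1.9 percentage points high. For a neighbour flask with J at 0.080 M and E as in the flask, the crossing share, taken inversely with the J charged, is 45.2%, the north ratio gives 49.9%, and that neighbour held 49.2% X.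

(Readings and results come from a simulation for an exercise; scatter was added.)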